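The oxolane (ring atoms O1, C2, C3, C4, C5) is made by contracting an oxan-4-one. The plan exploits the cis pair at C3/C4: the exocyclic oxymethyl carbon on C3 is the ketone carbon of the pyranone, extruded in a photochemical Wolff rearrangement, and the benzylic carbon on C4 carries a hydroxyl that captures the resulting ketene. One operation therefore contracts the ring, sets C3 and locks C3/C4 cis in a fused γ-lactone. The precursor, a 3-diazo-2-aryl-5-[aryl(hydroxy)methyl]oxan-4-one, comes from O-benzylvanillin (used twice) and a silyloxydiene by asymmetric hetero-Diels–Alder reaction, reductive aldol and diazo transfer. Lactone reduction, acylation and hydrogenolysis finish the synthesis.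

Key step: step 6

Abbreviation: Ar = 4-(benzyloxy)-3-methoxyphenyl.

Assumption: (S)-BINOL/Ti(OiPr)4 is taken to direct the diene to the Si face of the aldehyde carbonyl, which gives the 2S adduct; if the sense were opposite, (R)-BINOL would be used.

Step 1
Reactants: 1 4-(benzyloxy)-3-methoxybenzaldehyde; 2 (E)-1-methoxy-3-(trimethylsilyloxy)buta-1,3-diene
Product: 4 (2S)-2-Ar-2,3-dihydro-4H-pyran-4-one, via silylated aldol adduct 3 (not isolated)
Conditions: (S)-BINOL (20 mol%), Ti(OiPr)4 (10 mol%), 4 Å MS, Et2O, −20 °C; then CF3CO2H, CH2Cl2, 0 °C; aqueous work-up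
Reagents that add atoms: none
Why: Enantioselective hetero-Diels–Alder reaction (Mukaiyama aldol addition of the silyloxydiene to the titanium–BINOL-bound aldehyde, then acid-induced cyclisation with loss of methanol), in which the chiral titanium complex selects the Si face of the aldehyde and so sets C2 (S), the centre from which all others are later derived.

Step 2
Reactants: 4 (2S)-2-Ar-2,3-dihydro-4H-pyran-4-one; 1 4-(benzyloxy)-3-methoxybenzaldehyde
Product: 6 (2S)-2-Ar-5-[Ar(hydroxy)methyl]oxan-4-one as a mixture of epimers, via lithium enolate 5 (not isolated)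
Conditions: LiBH(s-Bu)3, THF, −78 °C; then 1, −78 °C; AcOH quench at −78 °C
Reagents that add atoms: none
Why: Conjugate hydride addition to the vinylogous ester should give only the C4–C5 lithium enolate 5, which is trapped by a second equivalent of 1 (reductive aldol), so the second aryl carbon is attached at C5 without a regiochemical question; C5 is not controlled here and is corrected in step 3, and the carbinol centre is deleted in step 9.

Step 3
Reactants: 6 (2S)-2-Ar-5-[Ar(hydroxy)methyl]oxan-4-one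
Product: 7 (2S,5R)-2-Ar-5-{Ar[(triethylsilyl)oxy]methyl}oxan-4-one (2,5-trans)
Conditions: Et3SiCl, imidazole, DMF, 0 °C to rt; then DBU (0.2 equiv), CH2Cl2, rt
Reagents that add atoms: chlorotriethylsilane, CC[Si](Cl)(CC)CC
Why: Silylation of the secondary alcohol blocks retro-aldol and alkoxide chemistry in step 4, and base-mediated enolisation should then equilibrate the epimerisable C5 to the diequatorial 2,5-trans oxanone (thermodynamic control relayed from C2), which fixes the later C4 of the oxolane as R.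

Step 4
Reactants: 7 (2S,5R)-2-Ar-5-{Ar[(triethylsilyl)oxy]methyl}oxan-4-one
Product: 9 (2R,5R)-2-Ar-3-diazo-5-{Ar[(triethylsilyl)oxy]methyl}oxan-4-one, via trifluoroacetyl ketone 8 (not isolated)
Conditions: LiN(SiMe3)2, THF, −78 °C, then CF3CO2CH2CF3; aq. HCl work-up; then 4-acetamidobenzenesulfonyl azide, Et3N, H2O (1 equiv), MeCN, rt
Reagents that add atoms: 4-acetamidobenzenesulfonyl azide, CC(=O)Nc1ccc(cc1)S(=O)(=O)N=[N+]=[N-] (the two diazo nitrogens); 2,2,2-trifluoroethyl trifluoroacetate, O=C(OCC(F)(F)F)C(F)(F)F (trifluoroacetyl group of intermediate 8 only)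
Why: Detrifluoroacetylative diazo transfer, in which kinetic deprotonation occurs at the only α-methylene (C3; C5 is tertiary and hindered), C-trifluoroacetylation activates that position and the sulfonyl azide then delivers N2 with loss of the trifluoroacetyl group as the N-sulfonyl amide, leaving C2 and C5 spatially untouched (the C2 descriptor changes from S to R only through CIP priorities).

Step 5
Reactants: 9 (2R,5R)-2-Ar-3-diazo-5-{Ar[(triethylsilyl)oxy]methyl}oxan-4-one
Product: 10 (2R,5R)-2-Ar-3-diazo-5-[Ar(hydroxy)methyl]oxan-4-one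
Conditions: Bu4NF, AcOH (1:1), THF, 0 °C
Reagents that add atoms: none
Why: Buffered fluoride desilylation should free the hydroxyl while the acetic acid prevents alkoxide-driven retro-aldol of the β-hydroxy ketone, and α-diazo ketones tolerate these conditions.

Step 6
Reactants: 10 (2R,5R)-2-Ar-3-diazo-5-[Ar(hydroxy)methyl]oxan-4-one
Product: 12 (3aR,6S,6aS)-3,6-di-Ar-tetrahydro-1H,3H-furo[3,4-c]furan-1-one (cis-fused; both epimers at C3), via ketene 11 (not isolated)
Conditions: hν (350 nm), dry CH2Cl2 (0.005 M), rt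
Reagents that add atoms: none
Why: Irradiation expels N2 from the s-cis-locked cyclic α-diazo ketone with concerted 1,2-shift of C5 from the carbonyl carbon to the diazo carbon, so the oxan-4-one contracts to an oxolane whose C3 carries the extruded carbonyl carbon as a ketene (11); C5 migrates with retention and C2 is untouched, so the 2,5-trans relationship of 10 becomes the 2,4-trans relationship of the oxolane. The closest known reaction type is the photochemical Wolff ring contraction of cyclic 2-diazo ketones with intramolecular capture of the ketene by a hydroxyl group. The oxolane ring arises by ring contraction (1,2-alkyl shift), and the γ-lactone closes by 5-exo-dig addition of the side-chain hydroxyl oxygen to the central ketene carbon, followed by tautomerisation of the lactone enol. The one new stereocentre, C3 of the oxolane (C6a of the lactone), is set in that protonation: only the cis-fused bicyclo[3.3.0] lactone is accessible, so the carboxyl carbon must stand cis to the C4 side chain and hence trans to the C2 aryl group. The step needs the Wolff shift to outrun carbene 1,2-hydride shift from C2 and O–H insertion, and intramolecular ketene capture to outrun dimerisation; the locked s-cis geometry, direct irradiation without a metal and high dilution in a non-nucleophilic solvent should secure this, and C5 is the only group that can migrate.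

Step 7
Reactants: 12 (3aR,6S,6aS)-3,6-di-Ar-tetrahydro-1H,3H-furo[3,4-c]furan-1-one
Product: 13 [(2S,3R,4R)-2-Ar-4-[Ar(hydroxy)methyl]oxolan-3-yl]methanol
Conditions: LiAlH4, THF, 0 °C; non-acidic work-up
Reagents that add atoms: none
Why: Hydride reduction of the γ-lactone should give the diol with no stereocentre touched, and the work-up is kept non-acidic because the electron-rich benzylic alcohol could otherwise ionise and cyclise onto the primary hydroxyl.

Step 8
Reactants: 13 [(2S,3R,4R)-2-Ar-4-[Ar(hydroxy)methyl]oxolan-3-yl]methanol; 14 3-methylbutanoyl chloride (two equivalents are consumed, one per hydroxyl)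
Product: 15 [(2S,3R,4R)-2-Ar-4-{Ar[(3-methylbutanoyl)oxy]methyl}oxolan-3-yl]methyl 3-methylbutanoate
Conditions: 14 (2.5 equiv), pyridine, DMAP (cat.), CH2Cl2, 0 °C to rt
Reagents that add atoms: 3-methylbutanoyl chloride (the second equivalent of 14, which acylates the benzylic hydroxyl), CC(C)CC(Cl)=O
Why: Exhaustive O-acylation of both hydroxyls with two equivalents of the acid chloride (nucleophilic catalysis by DMAP) installs the 3-methylbutanoate that the target keeps on the primary oxygen and places on the benzylic oxygen an acyloxy group that is a good leaving group for hydrogenolysis.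

Step 9
Reactants: 15 [(2S,3R,4R)-2-Ar-4-{Ar[(3-methylbutanoyl)oxy]methyl}oxolan-3-yl]methyl 3-methylbutanoate
Product: 16 (+)-9'-isovaleroxylariciresinol, [(2S,3R,4R)-2-(4-hydroxy-3-methoxyphenyl)-4-[(4-hydroxy-3-methoxyphenyl)methyl]oxolan-3-yl]methyl 3-methylbutanoate
Conditions: H2 (1 atm), Pd/C, EtOAc, rt
Reagents that add atoms: none
Why: Palladium-catalysed hydrogenolysis should cleave the two aryl benzyl ethers and the activated benzylic C–O bond of the secondary ester to leave the benzylic CH2, while the primary ester is inert and the less activated benzylic ether bond C2–O1 of the oxolane reacts more slowly, so the reaction is stopped once the benzylic ester is consumed and no stereocentre is affected.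

Compound list
1 | 4-(benzyloxy)-3-methoxybenzaldehyde (O-benzylvanillin) | O=Cc1ccc(OCc2ccccc2)c(OC)c1 | starting material
2 | (E)-1-methoxy-3-(trimethylsilyloxy)buta-1,3-diene | CO/C=C/C(=C)O[Si](C)(C)C | starting material
3 | (1E,5S)-5-Ar-1-methoxy-5-(trimethylsilyloxy)pent-1-en-3-one | CO/C=C/C(=O)C[C@H](O[Si](C)(C)C)c1ccc(OCc2ccccc2)c(OC)c1 | intermediate
4 | (2S)-2-Ar-2,3-dihydro-4H-pyran-4-one | O=C1C=CO[C@H](c2ccc(OCc3ccccc3)c(OC)c2)C1 | intermediate
5 | lithium (2S)-2-Ar-3,6-dihydro-2H-pyran-4-olate | [Li+].[O-]C1=CCO[C@H](c2ccc(OCc3ccccc3)c(OC)c2)C1 | intermediate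
6 | (2S)-2-Ar-5-[Ar(hydroxy)methyl]oxan-4-one, epimers at C5 and at the carbinol carbon | O=C1C[C@@H](c2ccc(OCc3ccccc3)c(OC)c2)OCC1C(O)c1ccc(OCc2ccccc2)c(OC)c1 | intermediate
7 | (2S,5R)-2-Ar-5-{Ar[(triethylsilyl)oxy]methyl}oxan-4-one, 2,5-trans, carbinol epimers | O=C1C[C@@H](c2ccc(OCc3ccccc3)c(OC)c2)OC[C@@H]1C(O[Si](CC)(CC)CC)c1ccc(OCc2ccccc2)c(OC)c1 | intermediate
8 | (2S,5R)-2-Ar-5-{Ar[(triethylsilyl)oxy]methyl}-3-(trifluoroacetyl)oxan-4-one, C3 undefined (enolised) | O=C1C(C(=O)C(F)(F)F)[C@@H](c2ccc(OCc3ccccc3)c(OC)c2)OC[C@@H]1C(O[Si](CC)(CC)CC)c1ccc(OCc2ccccc2)c(OC)c1 | intermediate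
9 | (2R,5R)-2-Ar-3-diazo-5-{Ar[(triethylsilyl)oxy]methyl}oxan-4-one, 2,5-trans | O=C1C(=[N+]=[N-])[C@@H](c2ccc(OCc3ccccc3)c(OC)c2)OC[C@@H]1C(O[Si](CC)(CC)CC)c1ccc(OCc2ccccc2)c(OC)c1 | intermediate
10 | (2R,5R)-2-Ar-3-diazo-5-[Ar(hydroxy)methyl]oxan-4-one, 2,5-trans | O=C1C(=[N+]=[N-])[C@@H](c2ccc(OCc3ccccc3)c(OC)c2)OC[C@@H]1C(O)c1ccc(OCc2ccccc2)c(OC)c1 | intermediate
11 | (2R,4R)-2-Ar-4-[Ar(hydroxy)methyl]-3-(oxomethylidene)oxolane (ketene), 2,4-trans | O=C=C1[C@@H](c2ccc(OCc3ccccc3)c(OC)c2)OC[C@@H]1C(O)c1ccc(OCc2ccccc2)c(OC)c1 | intermediate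
12 | (3aR,6S,6aS)-3,6-di-Ar-tetrahydro-1H,3H-furo[3,4-c]furan-1-one, cis-fused, epimers at C3 | O=C1OC(c2ccc(OCc3ccccc3)c(OC)c2)[C@H]2CO[C@H](c3ccc(OCc4ccccc4)c(OC)c3)[C@@H]12 | intermediate
13 | [(2S,3R,4R)-2-Ar-4-[Ar(hydroxy)methyl]oxolan-3-yl]methanol, carbinol epimers | OC(c1ccc(OCc2ccccc2)c(OC)c1)[C@H]1CO[C@H](c2ccc(OCc3ccccc3)c(OC)c2)[C@H]1CO | intermediate
14 | 3-methylbutanoyl chloride (isovaleryl chloride) | CC(C)CC(Cl)=O | starting material
15 | [(2S,3R,4R)-2-Ar-4-{Ar[(3-methylbutanoyl)oxy]methyl}oxolan-3-yl]methyl 3-methylbutanoate, carbinol epimers | CC(C)CC(=O)OC(c1ccc(OCc2ccccc2)c(OC)c1)[C@H]1CO[C@H](c2ccc(OCc3ccccc3)c(OC)c2)[C@H]1COC(=O)CC(C)C | intermediate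
16 | (+)-9'-isovaleroxylariciresinol, [(2S,3R,4R)-2-(4-hydroxy-3-methoxyphenyl)-4-[(4-hydroxy-3-methoxyphenyl)methyl]oxolan-3-yl]methyl 3-methylbutanoate | COc1cc(C[C@H]2CO[C@H](c3ccc(O)c(OC)c3)[C@H]2COC(=O)CC(C)C)ccc1O | target

Total step count: 9. Longest linear sequence: 9 steps (from 1 to 16).

Steps most likely to fail, with fallbacks

Step 6. The free hydroxyl may intercept the carbene or the ketene in an unwanted sense (O–H insertion, intermolecular ester formation), or the carbene may undergo 1,2-hydride shift from C2 before the ring contracts. The fallback sets out from compound 9 and separates ring contraction from lactonisation. The silyl ether 9 is irradiated in methanol, so that the solvent captures the ketene and gives methyl (2S,4R)-2-Ar-4-{Ar[(triethylsilyl)oxy]methyl}oxolane-3-carboxylate F1 as both C3 epimers. Bu4NF/AcOH then gives methyl (2S,4R)-2-Ar-4-[Ar(hydroxy)methyl]oxolane-3-carboxylate F2. DBU in toluene epimerises C3 of the ester, and because only the 3,4-cis isomer can close the γ-lactone, the mixture should funnel into compound 12, where the route is rejoined.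

Step 3. Equilibration at C5 may be incomplete, silanol may be lost by β-elimination to the arylidene ketone, or C2 may erode through reversible opening of the ring. The fallback sets out from compound 4 and installs the side chain before the enolate is made, so that C5 is set by protonation. Iodination (I2, pyridine, CH2Cl2) gives (2S)-2-Ar-5-iodo-2,3-dihydro-4H-pyran-4-one F3. Nozaki–Hiyama–Kishi coupling with 1 (CrCl2, cat. NiCl2, DMF) gives (2S)-2-Ar-5-[Ar(hydroxy)methyl]-2,3-dihydro-4H-pyran-4-one F4, and silylation (Et3SiCl, imidazole) gives (2S)-2-Ar-5-{Ar[(triethylsilyl)oxy]methyl}-2,3-dihydro-4H-pyran-4-one F5. Conjugate reduction with LiBH(s-Bu)3 at −78 °C and kinetic protonation of the enolate (axial delivery of the proton, side chain equatorial) should return to compound 7.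

Step 9. The benzylic C2–O1 bond of the oxolane may be hydrogenolysed (over-reduction), or cleavage of the benzylic ester may be incomplete. The fallback sets out from compound 13 and removes the benzylic oxygen by a radical path. Selective acylation of the primary hydroxyl with one equivalent of 14 (2,4,6-collidine, CH2Cl2, −78 °C) gives [(2S,3R,4R)-2-Ar-4-[Ar(hydroxy)methyl]oxolan-3-yl]methyl 3-methylbutanoate F6. 1,1'-Thiocarbonyldiimidazole gives the O-(imidazol-1-ylthiocarbonyl) derivative F7, and Barton–McCombie deoxygenation (Bu3SnH, AIBN, toluene, 80 °C) gives [(2S,3R,4R)-2-Ar-4-(Ar-methyl)oxolan-3-yl]methyl 3-methylbutanoate F8. A brief hydrogenolysis (Pd/C, H2, EtOAc), which now only has to remove the two aryl benzyl ethers, returns to compound 16.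

Further compounds
F1 | step 6 | methyl (2S,4R)-2-Ar-4-{Ar[(triethylsilyl)oxy]methyl}oxolane-3-carboxylate, C3 epimers | COC(=O)C1[C@@H](c2ccc(OCc3ccccc3)c(OC)c2)OC[C@@H]1C(O[Si](CC)(CC)CC)c1ccc(OCc2ccccc2)c(OC)c1
F2 | step 6 | methyl (2S,4R)-2-Ar-4-[Ar(hydroxy)methyl]oxolane-3-carboxylate, C3 epimers | COC(=O)C1[C@@H](c2ccc(OCc3ccccc3)c(OC)c2)OC[C@@H]1C(O)c1ccc(OCc2ccccc2)c(OC)c1
F3 | step 3 | (2S)-2-Ar-5-iodo-2,3-dihydro-4H-pyran-4-one | O=C1C(I)=CO[C@H](c2ccc(OCc3ccccc3)c(OC)c2)C1
F4 | step 3 | (2S)-2-Ar-5-[Ar(hydroxy)methyl]-2,3-dihydro-4H-pyran-4-one | O=C1C(C(O)c2ccc(OCc3ccccc3)c(OC)c2)=CO[C@H](c2ccc(OCc3ccccc3)c(OC)c2)C1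
F5 | step 3 | (2S)-2-Ar-5-{Ar[(triethylsilyl)oxy]methyl}-2,3-dihydro-4H-pyran-4-one | O=C1C(C(O[Si](CC)(CC)CC)c2ccc(OCc3ccccc3)c(OC)c2)=CO[C@H](c2ccc(OCc3ccccc3)c(OC)c2)C1
F6 | step 9 | [(2S,3R,4R)-2-Ar-4-[Ar(hydroxy)methyl]oxolan-3-yl]methyl 3-methylbutanoate | OC(c1ccc(OCc2ccccc2)c(OC)c1)[C@H]1CO[C@H](c2ccc(OCc3ccccc3)c(OC)c2)[C@H]1COC(=O)CC(C)C
F7 | step 9 | [(2S,3R,4R)-2-Ar-4-{Ar[(1H-imidazol-1-ylcarbonothioyl)oxy]methyl}oxolan-3-yl]methyl 3-methylbutanoate | S=C(OC(c1ccc(OCc2ccccc2)c(OC)c1)[C@H]1CO[C@H](c2ccc(OCc3ccccc3)c(OC)c2)[C@H]1COC(=O)CC(C)C)n1ccnc1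
F8 | step 9 | [(2S,3R,4R)-2-Ar-4-(Ar-methyl)oxolan-3-yl]methyl 3-methylbutanoate | COc1cc(C[C@H]2CO[C@H](c3ccc(OCc4ccccc4)c(OC)c3)[C@H]2COC(=O)CC(C)C)ccc1OCc1ccccc1
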